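**Strategy.** Both tetrahydroisoquinolines are the same (1R,3R)-8-hydroxy-1,3-dimethyl unit, so one boronate building block serves twice. Its nitrogen ring is closed at N2–C3 by intramolecular hydroamination of (R)-1-[2-allyl-6-(benzyloxy)phenyl]ethanamine: one operation forms the ring and the C3 stereocentre. The step exploits the peri relationship between the C8 oxygen on the benzo ring and the C1 methyl, which holds that methyl pseudoaxial and steers the new C3 methyl equatorial, trans. The binaphthalene core comes from two isomeric methyljuglones: a Diels–Alder-derived 3-bromo-7-methyljuglone ether and a plumbagin-derived boronate are joined by Suzuki coupling; the quinone oxygens then become the two triflates for a double Suzuki coupling.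

Key step: step 6

Remark: the structure defines only the four carbon stereocentres; the hindered aryl–aryl axis between isoquinoline C5 and C1 of naphthalene B is undefined, so both rotamers about it are taken as the target and should form together in step 19 (separable by HPLC if one is wanted).

Locants: naphthalene A (from 15) keeps 7-methyljuglone numbering; naphthalene B (from 16) keeps plumbagin numbering.

**Step 1**
Reactants: 1 2-bromo-6-hydroxybenzaldehyde
Product: 2 2-(benzyloxy)-6-bromobenzaldehyde
Conditions: BnBr, K2CO3, DMF, rt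
Reagents that add atoms: benzyl bromide BrCc1ccccc1
Why: Williamson etherification of the phenoxide, to which the aldehyde and the aryl bromide are inert.

**Step 2**
Reactants: 2 2-(benzyloxy)-6-bromobenzaldehyde
Product: 3 2-allyl-6-(benzyloxy)benzaldehyde
Conditions: allyltributylstannane, Pd(PPh3)4 (5 mol %), toluene, 100 °C; aq. KF work-up
Reagents that add atoms: allyltributylstannane C=CC[Sn](CCCC)(CCCC)CCCC
Why: Stille coupling of the formyl-activated aryl bromide with an allylstannane, which, unlike an allylboronate, does not add to the free aldehyde.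

**Step 3**
Reactants: 3 2-allyl-6-(benzyloxy)benzaldehyde
Product: 4 (S,E)-N-[2-allyl-6-(benzyloxy)benzylidene]-2-methylpropane-2-sulfinamide
Conditions: (S)-tert-butanesulfinamide, Ti(OEt)4 (2 equiv), THF, 60 °C
Reagents that add atoms: (S)-2-methylpropane-2-sulfinamide CC(C)(C)[S@](=O)N
Why: Ellman condensation, in which Ti(OEt)4 acts as Lewis acid and water scavenger and should give the E-aldimine without touching the alkene or the benzyl ether.

**Step 4**
Reactants: 4 (S,E)-N-[2-allyl-6-(benzyloxy)benzylidene]-2-methylpropane-2-sulfinamide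
Product: 5 (S)-N-[(1R)-1-(2-allyl-6-(benzyloxy)phenyl)ethyl]-2-methylpropane-2-sulfinamide
Conditions: MeMgBr (3 M in Et2O), CH2Cl2, −48 °C to rt; aq. NH4Cl; chromatography
Reagents that add atoms: methylmagnesium bromide C[Mg]Br
Why: Ellman Grignard addition in a non-coordinating solvent through a six-membered chair transition state with magnesium on the sulfinyl oxygen, so the (S)-sulfinyl group should deliver methyl to the face that gives the 1R centre, and the minor diastereomer is removed by chromatography.

**Step 5**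
Reactants: 5 (S)-N-[(1R)-1-(2-allyl-6-(benzyloxy)phenyl)ethyl]-2-methylpropane-2-sulfinamide
Product: 6 (1R)-1-[2-allyl-6-(benzyloxy)phenyl]ethan-1-amine
Conditions: HCl (4 M in dioxane), MeOH, rt; then aq. NaOH
Reagents that add atoms: none
Why: Acidic methanolysis of the N–S bond of the sulfinamide, which leaves the benzylic centre, the benzyl ether and the alkene untouched.

**Step 6**
Reactants: 6 (1R)-1-[2-allyl-6-(benzyloxy)phenyl]ethan-1-amine
Product: 7 (1R,3R)-8-(benzyloxy)-1,3-dimethyl-1,2,3,4-tetrahydroisoquinoline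
Conditions: La[N(SiMe3)2]3 (10 mol %), toluene, 90 °C, argon, sealed vessel
Reagents that add atoms: none
Why: The amide precatalyst is protonolysed by the primary amine to a La–NHR species, the terminal alkene of the ortho allyl group inserts into the La–N bond through a four-centre, chair-like transition state (N–C3 bond formed), and protonolysis of the resulting La–CH2 bond by a second amine molecule gives the C3 methyl group and regenerates the amide. The closest known reaction type is the rare-earth-catalysed intramolecular hydroamination/cyclisation of primary aminoalkenes to 2-methylpiperidines. The one ring closed is the nitrogen ring of the tetrahydroisoquinoline, by 6-exo-trig (Markovnikov) attack of nitrogen on the internal alkene carbon, favoured over 7-endo closure by the rigid ortho-phenylene tether. The new C3 centre is controlled by the existing C1 centre, relayed through the peri C8 benzyloxy group: 1,3-allylic strain with that group holds the C1 methyl pseudoaxial and the inserting CH2 terminus takes the equatorial site on C3, which should give the trans (1R,3R) isomer. The step needs exo regioselectivity, trans diastereoselectivity and no prior migration of the allyl double bond; the terminal alkene, the peri substituent and a substrate carrying only an ether, an alkene and the amine secure this, and any cis isomer is removed by chromatography.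

**Step 7**
Reactants: 7 (1R,3R)-8-(benzyloxy)-1,3-dimethyl-1,2,3,4-tetrahydroisoquinoline
Product: 8 (1R,3R)-8-(benzyloxy)-5-bromo-1,3-dimethyl-1,2,3,4-tetrahydroisoquinoline
Conditions: NBS (1.05 equiv), AcOH, rt, dark; then aq. NaOH
Reagents that add atoms: N-bromosuccinimide O=C1CCC(=O)N1Br
Why: Electrophilic aromatic bromination para to the benzyloxy group (C5), with the amine protonated by the acetic acid solvent so that N-bromination and benzylic oxidation are suppressed.

**Step 8**
Reactants: 8 (1R,3R)-8-(benzyloxy)-5-bromo-1,3-dimethyl-1,2,3,4-tetrahydroisoquinoline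
Product: 9 (1R,3R)-8-(benzyloxy)-1,3-dimethyl-5-(4,4,5,5-tetramethyl-1,3,2-dioxaborolan-2-yl)-1,2,3,4-tetrahydroisoquinoline
Conditions: bis(pinacolato)diboron, Pd(dppf)Cl2 (5 mol %), KOAc, dioxane, 90 °C
Reagents that add atoms: bis(pinacolato)diboron CC1(C)OB(OC1(C)C)B1OC(C)(C)C(C)(C)O1
Why: Miyaura borylation of the aryl bromide, in which KOAc is too weak a base for Suzuki homocoupling and the doubly α-branched secondary amine should not undergo N-arylation.

**Step 9**
Reactants: 10 methyl 3-methylbut-2-enoate
Product: 11 1-methoxy-3-methyl-1-(trimethylsilyloxy)buta-1,3-diene (ketene acetal geometry not defined)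
Conditions: lithium diisopropylamide, THF, −78 °C; then Me3SiCl, −78 °C to rt; distillation
Reagents that add atoms: chlorotrimethylsilane C[Si](C)(C)Cl
Why: Kinetic γ-deprotonation of the senecioate gives the dienolate, which is O-silylated to the vinylketene acetal (Brassard-type diene).

**Step 10**
Reactants: 11 1-methoxy-3-methyl-1-(trimethylsilyloxy)buta-1,3-diene; 12 2,6-dibromo-1,4-benzoquinone
Product: 14 3-bromo-5-hydroxy-7-methylnaphthalene-1,4-dione, via Diels–Alder cycloadduct 13 (not isolated)
Conditions: toluene, −30 °C to rt; then silica gel, dilute aq. HCl/THF, rt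
Reagents that add atoms: none
Why: Regioselective Diels–Alder reaction in which the nucleophilic CH2 terminus of the diene bonds to the unsubstituted carbon of a bromoalkene unit, followed by loss of HBr and methanol and desilylation, which aromatises the new ring and places the hydroxyl peri to the carbonyl next to the retained bromine.

**Step 11**
Reactants: 14 3-bromo-5-hydroxy-7-methylnaphthalene-1,4-dione
Product: 15 3-bromo-5-methoxy-7-methylnaphthalene-1,4-dione
Conditions: MeI, Ag2O, CH2Cl2, rt, dark
Reagents that add atoms: iodomethane CI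
Why: Neutral O-methylation of the chelated peri hydroxyl with Ag2O/MeI, which avoids nucleophilic bases that would attack the bromoquinone.

**Step 12**
Reactants: 16 plumbagin (5-hydroxy-2-methylnaphthalene-1,4-dione)
Product: 17 5-(methoxymethoxy)-2-methylnaphthalene-1,4-dione
Conditions: MOMCl, iPr2NEt, CH2Cl2, 0 to 40 °C
Reagents that add atoms: chloromethyl methyl ether COCCl
Why: O-alkylation of the chelated phenol with MOMCl and a non-nucleophilic amine base that does not add to the quinone.

**Step 13**
Reactants: 17 5-(methoxymethoxy)-2-methylnaphthalene-1,4-dione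
Product: 19 4,8-bis(methoxymethoxy)-3-methylnaphthalen-1-ol (plumbagin numbering: C1–OMOM, C4–OH, C5–OMOM), via hydroquinone 18 (not isolated)
Conditions: Na2S2O4, EtOAc/H2O, rt; organic phase dried under argon; then MOMCl (1.05 equiv), iPr2NEt, CH2Cl2, −20 to 0 °C
Reagents that add atoms: chloromethyl methyl ether COCCl
Why: Dithionite reduction gives the hydroquinone, whose C4 hydroxyl is hydrogen-bonded to and shielded by the peri C5 oxygen, so one equivalent of MOMCl should react at the free C1 hydroxyl.

**Step 14**
Reactants: 19 4,8-bis(methoxymethoxy)-3-methylnaphthalen-1-ol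
Product: 20 4-methoxy-1,5-bis(methoxymethoxy)-2-methylnaphthalene
Conditions: MeI, K2CO3, DMF, 40 °C
Reagents that add atoms: iodomethane CI
Why: Williamson methylation of the remaining peri hydroxyl under basic conditions to which MOM ethers are stable.

**Step 15**
Reactants: 20 4-methoxy-1,5-bis(methoxymethoxy)-2-methylnaphthalene
Product: 21 2-[4-methoxy-1,5-bis(methoxymethoxy)-2-methylnaphthalen-6-yl]-4,4,5,5-tetramethyl-1,3,2-dioxaborolane
Conditions: n-BuLi, TMEDA, THF, −20 to 0 °C; then 2-isopropoxy-4,4,5,5-tetramethyl-1,3,2-dioxaborolane, −78 °C to rt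
Reagents that add atoms: 2-isopropoxy-4,4,5,5-tetramethyl-1,3,2-dioxaborolane CC(C)OB1OC(C)(C)C(C)(C)O1
Why: Directed ortho-metalation, in which the C5 OMOM group directs lithiation to C6, the only ring C–H ortho to a MOM ether, and the aryllithium is trapped by the borate ester.

**Step 16**
Reactants: 15 3-bromo-5-methoxy-7-methylnaphthalene-1,4-dione; 21 2-[4-methoxy-1,5-bis(methoxymethoxy)-2-methylnaphthalen-6-yl]-4,4,5,5-tetramethyl-1,3,2-dioxaborolane
Product: 22 5-methoxy-3-[4-methoxy-1,5-bis(methoxymethoxy)-2-methylnaphthalen-6-yl]-7-methylnaphthalene-1,4-dione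
Conditions: Pd(dppf)Cl2 (5 mol %), CsF, DME, 70 °C
Reagents that add atoms: none
Why: Suzuki–Miyaura coupling of an activated bromoquinone with an aryl pinacol boronate under anhydrous fluoride activation, which avoids hydroxide substitution at the bromoquinone.

**Step 17**
Reactants: 22 5-methoxy-3-[4-methoxy-1,5-bis(methoxymethoxy)-2-methylnaphthalen-6-yl]-7-methylnaphthalene-1,4-dione
Product: 23 tetraol: naphthalene A 1,4-diol (5-OMe, 7-Me) joined at C3 to C6 of naphthalene B 1,5-diol (4-OMe, 2-Me)
Conditions: SnCl2·2H2O, conc. HCl, THF/MeOH, 0 to 40 °C, argon; used crude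
Reagents that add atoms: none
Why: SnCl2 in HCl reduces the quinone to the hydroquinone while acidic methanol cleaves both MOM acetals, all under reducing conditions that shield the electron-rich naphthols from air.

**Step 18**
Reactants: 23 tetraol
Product: 24 bis-triflate: triflate at C1–O of naphthalene A and at C1–O of naphthalene B, free hydroxyls at A C4 and B C5
Conditions: PhNTf2 (2.1 equiv), Et3N, CH2Cl2, −20 to 0 °C, argon
Reagents that add atoms: N-phenylbis(trifluoromethanesulfonimide) O=S(=O)(N(c1ccccc1)S(=O)(=O)C(F)(F)F)C(F)(F)F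
Why: Chemoselective O-sulfonylation with a mild triflating agent, in which the two hydroxyls peri to a methoxy group are hydrogen-bonded and flanked by the ortho aryl, so the two C1 hydroxyls should react first.

**Step 19**
Reactants: 24 bis-triflate; 9 (1R,3R)-8-(benzyloxy)-1,3-dimethyl-5-(4,4,5,5-tetramethyl-1,3,2-dioxaborolan-2-yl)-1,2,3,4-tetrahydroisoquinoline (2.6 equiv)
Product: 25 bis(O-benzyl) target: both C1 positions of the binaphthalene carry the (1R,3R)-8-(benzyloxy)-1,3-dimethyl-1,2,3,4-tetrahydroisoquinolin-5-yl group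
Conditions: Pd(OAc)2 (10 mol %), SPhos (20 mol %), K3PO4, toluene/H2O 10:1, 100 °C
Reagents that add atoms: none
Why: Twofold Suzuki–Miyaura coupling of hindered aryl triflates with a dialkylbiarylphosphine ligand, which forms the di-ortho- and tri-ortho-substituted biaryl bonds without touching the four stereocentres, the hindered axis arising as a rotamer pair.

**Step 20**
Reactants: 25 bis(O-benzyl) target
Product: 26 CNP0077060.1 (target)
Conditions: H2 (1 atm), Pd/C (10 wt% Pd), MeOH/EtOAc, AcOH (2 equiv), rt
Reagents that add atoms: none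
Why: Hydrogenolysis of the two benzyl aryl ethers, which should leave the naphthalene rings, the methyl ethers and the ring C–N bonds of the protonated amines intact.

**Compound list**
1 | 2-bromo-6-hydroxybenzaldehyde | O=Cc1c(O)cccc1Br | starting material
2 | 2-(benzyloxy)-6-bromobenzaldehyde | O=Cc1c(OCc2ccccc2)cccc1Br | intermediate
3 | 2-allyl-6-(benzyloxy)benzaldehyde | O=Cc1c(OCc2ccccc2)cccc1CC=C | intermediate
4 | (S,E)-N-[2-allyl-6-(benzyloxy)benzylidene]-2-methylpropane-2-sulfinamide | CC(C)(C)[S@](=O)/N=C/c1c(OCc2ccccc2)cccc1CC=C | intermediate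
5 | (S)-N-[(1R)-1-(2-allyl-6-(benzyloxy)phenyl)ethyl]-2-methylpropane-2-sulfinamide | C[C@@H](N[S@@](=O)C(C)(C)C)c1c(OCc2ccccc2)cccc1CC=C | intermediate
6 | (1R)-1-[2-allyl-6-(benzyloxy)phenyl]ethan-1-amine | C[C@@H](N)c1c(OCc2ccccc2)cccc1CC=C | intermediate
7 | (1R,3R)-8-(benzyloxy)-1,3-dimethyl-1,2,3,4-tetrahydroisoquinoline | c1ccc(OCc2ccccc2)c3c1C[C@@H](C)N[C@@H]3C | intermediate
8 | (1R,3R)-8-(benzyloxy)-5-bromo-1,3-dimethyl-1,2,3,4-tetrahydroisoquinoline | Brc1ccc(OCc2ccccc2)c3c1C[C@@H](C)N[C@@H]3C | intermediate
9 | (1R,3R)-8-(benzyloxy)-1,3-dimethyl-5-(4,4,5,5-tetramethyl-1,3,2-dioxaborolan-2-yl)-1,2,3,4-tetrahydroisoquinoline | CC1(C)OB(OC1(C)C)c1ccc(OCc2ccccc2)c3c1C[C@@H](C)N[C@@H]3C | intermediate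
10 | methyl 3-methylbut-2-enoate | COC(=O)C=C(C)C | starting material
11 | 1-methoxy-3-methyl-1-(trimethylsilyloxy)buta-1,3-diene | COC(O[Si](C)(C)C)=CC(C)=C | intermediate
12 | 2,6-dibromo-1,4-benzoquinone | O=C1C=C(Br)C(=O)C(Br)=C1 | starting material
13 | 3,4a-dibromo-5-methoxy-7-methyl-5-(trimethylsilyloxy)-4a,5,8,8a-tetrahydronaphthalene-1,4-dione (cis-fused cycloadduct, configuration not assigned) | O=C1C=C(Br)C(=O)C2(Br)C(OC)(O[Si](C)(C)C)C=C(C)CC12 | intermediate
14 | 3-bromo-5-hydroxy-7-methylnaphthalene-1,4-dione | O=C1C=C(Br)C(=O)c2c(O)cc(C)cc12 | intermediate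
15 | 3-bromo-5-methoxy-7-methylnaphthalene-1,4-dione | O=C1C=C(Br)C(=O)c2c(OC)cc(C)cc12 | intermediate
16 | plumbagin (5-hydroxy-2-methylnaphthalene-1,4-dione) | CC1=CC(=O)c2c(O)cccc2C1=O | starting material
17 | 5-(methoxymethoxy)-2-methylnaphthalene-1,4-dione | CC1=CC(=O)c2c(OCOC)cccc2C1=O | intermediate
18 | 5-(methoxymethoxy)-2-methylnaphthalene-1,4-diol | Cc1cc(O)c2c(OCOC)cccc2c1O | intermediate
19 | 4,8-bis(methoxymethoxy)-3-methylnaphthalen-1-ol | Cc1cc(O)c2c(OCOC)cccc2c1OCOC | intermediate
20 | 4-methoxy-1,5-bis(methoxymethoxy)-2-methylnaphthalene | Cc1cc(OC)c2c(OCOC)cccc2c1OCOC | intermediate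
21 | 2-[4-methoxy-1,5-bis(methoxymethoxy)-2-methylnaphthalen-6-yl]-4,4,5,5-tetramethyl-1,3,2-dioxaborolane | Cc1cc(OC)c2c(OCOC)c(B3OC(C)(C)C(C)(C)O3)ccc2c1OCOC | intermediate
22 | 5-methoxy-3-[4-methoxy-1,5-bis(methoxymethoxy)-2-methylnaphthalen-6-yl]-7-methylnaphthalene-1,4-dione | O=C1C=C(c3ccc4c(OCOC)c(C)cc(OC)c4c3OCOC)C(=O)c2c(OC)cc(C)cc12 | intermediate
23 | 2-(1,5-dihydroxy-8-methoxy-6-methylnaphthalen-2-yl)-8-methoxy-6-methylnaphthalene-1,4-diol (tetraol) | COc1cc(C)cc2c(O)cc(-c3ccc4c(O)c(C)cc(OC)c4c3O)c(O)c12 | intermediate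
24 | bis-triflate of 23 at the two hydroxyls not peri to a methoxy group | COc1cc(C)cc2c(OS(=O)(=O)C(F)(F)F)cc(-c3ccc4c(OS(=O)(=O)C(F)(F)F)c(C)cc(OC)c4c3O)c(O)c12 | intermediate
25 | bis(O-benzyl) target, (1R,3R) in both isoquinolines, rotamer pair about the hindered axis | COc1cc(C)cc2c(-c3ccc(OCc7ccccc7)c4c3C[C@@H](C)N[C@@H]4C)cc(-c3ccc4c(-c5ccc(OCc8ccccc8)c6c5C[C@@H](C)N[C@@H]6C)c(C)cc(OC)c4c3O)c(O)c12 | intermediate
26 | CNP0077060.1 | COc1cc(C)cc2c(-c3ccc(O)c4c3C[C@@H](C)N[C@@H]4C)cc(-c3ccc4c(-c5ccc(O)c6c5C[C@@H](C)N[C@@H]6C)c(C)cc(OC)c4c3O)c(O)c12 | target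

**Step count.** Total: 20 steps. Longest linear sequence: 10 steps (steps 1–8, 19, 20).

**Steps most likely to fail**

1. Step 6. The ring closure may give poor trans/cis selectivity, the basic catalyst may move the allyl double bond into conjugation before insertion, or the benzyl ether may chelate and slow the catalyst. The fallback closes the same N–C3 bond stereospecifically and sets out from 6. NsCl/Et3N gives (R)-N-{1-[2-allyl-6-(benzyloxy)phenyl]ethyl}-2-nitrobenzenesulfonamide F1. Wacker oxidation (PdCl2, CuCl, O2, DMF/H2O) gives the methyl ketone F2. Reduction with (R)-2-methyl-CBS-oxazaborolidine and BH3·SMe2 (or a ketoreductase) gives the (S)-alcohol F3. An intramolecular Fukuyama–Mitsunobu reaction (PPh3, DIAD, THF) displaces the activated hydroxyl with inversion and gives the (1R,3R) N-nosyl tetrahydroisoquinoline F4. PhSH/K2CO3 in DMF removes the nosyl group and the route is rejoined at 7.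

2. Step 18. Discrimination among four hydroxyls may be incomplete (over-triflation or reaction at a peri hydroxyl), and the hydroquinone may reoxidise in air. The fallback unmasks the two sites one at a time and sets out from 22. Na2S2O4 reduction, which keeps the MOM ethers, gives the MOM-protected hydroquinone F5, which has a single hydroxyl that is not peri to a methoxy group. PhNTf2 (1 equiv) gives the monotriflate F6. HCl in MeOH removes both MOM groups to give the triol monotriflate F7. A second equivalent of PhNTf2 then has to pick one free C1 hydroxyl of naphthalene B out of three, and the route is rejoined at 24.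

3. Step 19. Oxidative addition into the electron-rich naphthoxide triflates may be slow, the second coupling at the tri-ortho-substituted axis may stall, and the boronate may protodeboronate. The fallback removes the phenoxide character and sets out from 24. BnBr/Cs2CO3 in DMF gives the di-O-benzyl bis-triflate F8. The same double Suzuki coupling with 9 on this neutral substrate gives the tetra-O-benzyl tetraaryl F9. Hydrogenolysis under the conditions of step 20 removes all four benzyl groups and the route is rejoined at 26.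

**Further compounds**
F1 | step 6 | (R)-N-{1-[2-allyl-6-(benzyloxy)phenyl]ethyl}-2-nitrobenzenesulfonamide | C[C@@H](NS(=O)(=O)c1ccccc1[N+](=O)[O-])c1c(OCc2ccccc2)cccc1CC=C
F2 | step 6 | (R)-N-{1-[2-(benzyloxy)-6-(2-oxopropyl)phenyl]ethyl}-2-nitrobenzenesulfonamide | C[C@@H](NS(=O)(=O)c1ccccc1[N+](=O)[O-])c1c(OCc2ccccc2)cccc1CC(C)=O
F3 | step 6 | N-{(1R)-1-[2-(benzyloxy)-6-((2S)-2-hydroxypropyl)phenyl]ethyl}-2-nitrobenzenesulfonamide | C[C@@H](NS(=O)(=O)c1ccccc1[N+](=O)[O-])c1c(OCc2ccccc2)cccc1C[C@H](C)O
F4 | step 6 | (1R,3R)-8-(benzyloxy)-1,3-dimethyl-2-(2-nitrobenzenesulfonyl)-1,2,3,4-tetrahydroisoquinoline | c1ccc(OCc2ccccc2)c3c1C[C@@H](C)N(S(=O)(=O)c4ccccc4[N+](=O)[O-])[C@@H]3C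
F5 | step 18 | 5-methoxy-3-[4-methoxy-1,5-bis(methoxymethoxy)-2-methylnaphthalen-6-yl]-7-methylnaphthalene-1,4-diol | COc1cc(C)cc2c(O)cc(-c3ccc4c(OCOC)c(C)cc(OC)c4c3OCOC)c(O)c12
F6 | step 18 | monotriflate of F5 at C1–O of naphthalene A | COc1cc(C)cc2c(OS(=O)(=O)C(F)(F)F)cc(-c3ccc4c(OCOC)c(C)cc(OC)c4c3OCOC)c(O)c12
F7 | step 18 | triol monotriflate (F6 without MOM groups) | COc1cc(C)cc2c(OS(=O)(=O)C(F)(F)F)cc(-c3ccc4c(O)c(C)cc(OC)c4c3O)c(O)c12
F8 | step 19 | di-O-benzyl ether of bis-triflate 24 | COc1cc(C)cc2c(OS(=O)(=O)C(F)(F)F)cc(-c3ccc4c(OS(=O)(=O)C(F)(F)F)c(C)cc(OC)c4c3OCc5ccccc5)c(OCc6ccccc6)c12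
F9 | step 19 | tetra-O-benzyl target, (1R,3R) in both isoquinolines | COc1cc(C)cc2c(-c3ccc(OCc7ccccc7)c4c3C[C@@H](C)N[C@@H]4C)cc(-c3ccc4c(-c5ccc(OCc8ccccc8)c6c5C[C@@H](C)N[C@@H]6C)c(C)cc(OC)c4c3OCc3ccccc3)c(OCc3ccccc3)c12
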